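## Retrosynthetic overview

1. The plan rests on the oxidised-iridoid core: in the cyclopenta[c]pyran, C1 and C3 are aldehyde-level carbons on either side of O2, and the fusion bond C4a–C7a joins the α-carbon of one enal (C1–C7a=C7) to the β-carbon of the other (C3–C4=C4a).
2. Target 30 ⇐ dihydropyran 29 (DDQ removes H-4a and H-5) ⇐ lactol 27 (acid: lactol dehydration, acetal cleavage).
3. 27 ⇐ acyclic (S)-acetoxy bis-enal 24 under amine catalysis: the cyclopentene ring closes first (C4a–C7a), the dihydropyran ring second (C1–O2).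
4. 24 ⇐ triol 20 (silylate the primary hydroxyls, acetylate, desilylate, oxidise) ⇐ alkylidene lactone 19 ⇐ Horner–Wadsworth–Emmons union of phosphono lactone 10 with aldehyde 18, chosen because a crossed aldol of two enolisable aldehydes would not be selective.
5. 10 ⇐ geranial + allylboronate (asymmetric allylboration sets the only stereocentre); 18 ⇐ methyl dimethoxyacetate + butenyl Grignard reagent + phosphonoacetate.

Key step: step 14

Assumption: the sense of induction in step 1 follows the known behaviour of aryl and alkenyl aldehydes with this acid (R acid gives R carbinol), so the S acid is used, and the configuration of 4 would be checked by Mosher ester analysis before the material is carried on; the enal geometries are drawn E as expected but do not matter, since both are erased in step 14.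

## Route

Step 1
Reactants: 1 geranial; 2 allylboronic acid pinacol ester
Product: 4 (4S,5E)-6,10-dimethylundeca-1,5,9-trien-4-ol, via pinacol borate ester 3 (not isolated)
Conditions: (S)-TRIP [(S)-3,3'-bis(2,4,6-triisopropylphenyl)-1,1'-binaphthyl-2,2'-diyl hydrogen phosphate] (5 mol %), toluene, −30 °C; aq. NaHCO3 work-up
Reagents that add atoms: none
Why: Chiral phosphoric-acid-catalysed allylboration through a chair Zimmerman–Traxler transition state in which the acid binds the boronate oxygen and the formyl hydrogen; the S acid should direct the allyl group to the Si face of the enal and so set the S carbinol centre.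

Step 2
Reactants: 4
Product: 6 (4S,5E)-6,10-dimethylundeca-5,9-diene-1,4-diol, via bis(9-BBN) adduct 5 (not isolated)
Conditions: 9-BBN (2.5 equiv), THF, 0 °C → rt; then NaOH, H2O2, 0 °C
Reagents that add atoms: hydrogen peroxide, OO
Why: Anti-Markovnikov hydroboration–oxidation in which 9-BBN distinguishes the monosubstituted alkene from the two trisubstituted ones; the stereocentre is not involved.

Step 3
Reactants: 6
Product: 8 (5S)-5-[(1E)-2,6-dimethylhepta-1,5-dien-1-yl]oxolan-2-one, via lactol 7 (not isolated)
Conditions: TEMPO (0.2 equiv), PhI(OAc)2 (3 equiv), CH2Cl2, rt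
Reagents that add atoms: none
Why: Oxidative lactonisation of a 1,4-diol (oxoammonium oxidation of the primary alcohol, lactol formation, second oxidation); the primary alcohol reacts first and the secondary allylic oxygen becomes the ring oxygen with its configuration intact.

Step 4
Reactants: 8
Product: 10 diethyl [(5S)-5-((1E)-2,6-dimethylhepta-1,5-dien-1-yl)-2-oxooxolan-3-yl]phosphonate (C3 epimers), via enol phosphate 9 (not isolated)
Conditions: LiN(i-Pr)2 (1.1 equiv), THF, −78 °C; ClP(O)(OEt)2; then LiN(i-Pr)2 (2.2 equiv), −78 → 0 °C; aq. NH4Cl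
Reagents that add atoms: diethyl chlorophosphate, CCOP(=O)(Cl)OCC
Why: O-phosphorylation of the lactone enolate followed by base-induced 1,3-phosphorus migration (vinyl phosphate to β-carbonyl phosphonate rearrangement) gives the α-phosphono lactone; the new C3 centre is lost again in step 8.

Step 5
Reactants: 11 methyl dimethoxyacetate; 12 but-3-enylmagnesium bromide
Product: 14 1,1-dimethoxyhex-5-en-2-one, via tetrahedral ROMgBr adduct 13 (not isolated)
Conditions: CH2=CHCH2CH2MgBr (1.05 equiv) added to the ester, THF, −78 °C; aq. NH4Cl at −78 °C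
Reagents that add atoms: none
Why: Mono-addition of a Grignard reagent to an α,α-dialkoxy ester, whose chelated tetrahedral magnesium alkoxide persists at −78 °C and releases the ketone only on quenching.

Step 6
Reactants: 14; 15 triethyl phosphonoacetate
Product: 16 ethyl (2E)-3-(dimethoxymethyl)hepta-2,6-dienoate
Conditions: NaH, THF, 0 °C → rt
Reagents that add atoms: none
Why: Horner–Wadsworth–Emmons olefination of an activated α-keto acetal, with the E isomer expected to predominate.

Step 7
Reactants: 16
Product: 18 ethyl (2E)-3-(dimethoxymethyl)-6-oxohex-2-enoate, via ozonide 17 (not isolated)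
Conditions: O3, CH2Cl2, −78 °C, Sudan Red 7B as end-point indicator; then Me2S, −78 °C → rt
Reagents that add atoms: ozone, [O-][O+]=O
Why: Ozonolysis with reductive work-up, in which the electron-rich monosubstituted alkene is cleaved well before the electron-poor trisubstituted enoate and the dye marks the end-point.

Step 8
Reactants: 10; 18
Product: 19 ethyl (2E,6E)-3-(dimethoxymethyl)-6-[(5S)-5-((1E)-2,6-dimethylhepta-1,5-dien-1-yl)-2-oxooxolan-3-ylidene]hex-2-enoate
Conditions: 10, NaH, THF, 0 °C; then 18, 0 °C → rt
Reagents that add atoms: none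
Why: Horner–Wadsworth–Emmons reaction of an α-phosphono-γ-butyrolactone with an aliphatic aldehyde gives the α-alkylidene lactone (the future C4=C4a bond, E expected); the pre-formed phosphonate anion is too weakly basic to disturb the aldehyde α-protons or the lactone stereocentre.

Step 9
Reactants: 19
Product: 20 (2E,6E,9S,10E)-3-(dimethoxymethyl)-7-(hydroxymethyl)-11,15-dimethylhexadeca-2,6,10,14-tetraene-1,9-diol
Conditions: i-Bu2AlH (7 equiv), CH2Cl2, −78 → −20 °C; aq. potassium sodium tartrate
Reagents that add atoms: none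
Why: 1,2-Reduction of the alkylidene lactone to the allylic 1,4-diol and of the enoate to the allylic alcohol, at a temperature where the hydride reagent leaves the dimethyl acetal alone.

Step 10
Reactants: 20
Product: 21 (2E,6E,9S,10E)-1-(tert-butyldimethylsilyloxy)-7-[(tert-butyldimethylsilyloxy)methyl]-3-(dimethoxymethyl)-11,15-dimethylhexadeca-2,6,10,14-tetraen-9-ol
Conditions: TBSCl (2.1 equiv), imidazole, CH2Cl2, −20 → 0 °C
Reagents that add atoms: tert-butyldimethylsilyl chloride, CC(C)(C)[Si](C)(C)Cl
Why: Sterically controlled silylation that takes the two primary allylic hydroxyls and leaves the more hindered secondary one free.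

Step 11
Reactants: 21
Product: 22 (2E,6E,9S,10E)-1-(tert-butyldimethylsilyloxy)-7-[(tert-butyldimethylsilyloxy)methyl]-3-(dimethoxymethyl)-11,15-dimethylhexadeca-2,6,10,14-tetraen-9-yl acetate
Conditions: Ac2O, Et3N, DMAP (cat.), CH2Cl2, 0 °C → rt
Reagents that add atoms: acetic anhydride, CC(=O)OC(C)=O
Why: DMAP-catalysed acylation of the only free hydroxyl, with retention because the C–O bond is not broken.

Step 12
Reactants: 22
Product: 23 (2E,6E,9S,10E)-1-hydroxy-7-(hydroxymethyl)-3-(dimethoxymethyl)-11,15-dimethylhexadeca-2,6,10,14-tetraen-9-yl acetate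
Conditions: HF·pyridine, pyridine, THF, 0 °C → rt
Reagents that add atoms: none
Why: Buffered fluoride cleavage of primary silyl ethers, under which the acetate neither migrates nor hydrolyses and the acetal survives.

Step 13
Reactants: 23
Product: 24 (2E,6E,9S,10E)-3-(dimethoxymethyl)-7-formyl-11,15-dimethyl-1-oxohexadeca-2,6,10,14-tetraen-9-yl acetate
Conditions: MnO2 (activated, 30 equiv), CH2Cl2, rt
Reagents that add atoms: none
Why: Neutral heterogeneous oxidation of both primary allylic alcohols to enals, tolerated by the acetal and the allylic acetate.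

Step 14
Reactants: 24
Product: 27 (2S,3E)-1-[7-(dimethoxymethyl)-1-hydroxy-1,4a,5,7a-tetrahydrocyclopenta[c]pyran-4-yl]-4,8-dimethylnona-3,7-dien-2-yl acetate (ring centres C1/C4a/C7a unassigned), via dienamine 25 (not isolated), via Michael adduct 26 (not isolated)
Conditions: pyrrolidine (20 mol %), PhCO2H (20 mol %), CH2Cl2 (0.05 M), 0 °C → rt; short SiO2 plug; used at once in step 15
Reagents that add atoms: none
Why: Pyrrolidine condenses with the C1 enal, benzoate removes a C6 proton to give dienamine 25, its α-carbon C7a adds to C4a of the C3 enal to give 26 after iminium hydrolysis, and the C3 enol oxygen then adds to the C1 carbonyl to give lactol 27. The closest known chemistry is the secondary-amine-catalysed dienamine (Rauhut–Currier-type) cyclisation of octa-2,6-dienedials of the 8-oxogeranial type, together with the enol-lactol closure that iridodial- and genipin-type dialdehydes undergo spontaneously. The cyclopentene ring closes by a 5-(enolexo)-exo-trig Michael addition (C4a–C7a) and the dihydropyran ring by 6-exo-trig attack of the enol oxygen on the C1 carbonyl (C1–O2). C4a and C7a should end cis because only the cis-fused adduct can lactolise and the trans adduct can revert through the dienamine; C1 is expected as an anomeric mixture; all three centres are removed in steps 15 and 16, and the acetoxy-bearing centre is remote and untouched. The step needs the C1 enal to act as donor through its α-carbon: the α-branch on the C3 enal slows its own iminium formation and would force the reverse closure to join two fully substituted carbons, the C7–C6–C5 tether makes γ-attack a three-ring closure, and the dimethyl acetal keeps the third formyl group silent. The reaction is stopped as soon as 24 is consumed so that further amine catalysis does not draw 27 into the conjugated cyclopentenecarbaldehyde tautomer.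

Step 15
Reactants: 27
Product: 29 (2S,3E)-1-(7-formyl-4a,5-dihydrocyclopenta[c]pyran-4-yl)-4,8-dimethylnona-3,7-dien-2-yl acetate, via lactol aldehyde 28 (not isolated)
Conditions: PPTS (0.2 equiv), acetone–H2O (20:1), rt; then solvent switch, PPTS, benzene, 4 Å molecular sieves, 50 °C
Reagents that add atoms: water, O
Why: Mild acid first hydrolyses the allylic dimethyl acetal and then ionises the lactol to an oxocarbenium ion that loses the doubly allylic H-7a (E1 dehydration) to give the conjugated dienyl ether; pyridinium tosylate is too weak an acid to ionise the allylic acetate.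

Step 16
Reactants: 29
Product: 30 (2S,3E)-1-(7-formylcyclopenta[c]pyran-4-yl)-4,8-dimethylnona-3,7-dien-2-yl acetate (target)
Conditions: DDQ (1.1 equiv), CH2Cl2, 0 °C → rt; aq. NaHCO3
Reagents that add atoms: none
Why: DDQ dehydrogenation, in which hydride abstraction from C4a gives a cyclopenta-fused pyrylium ion that loses H-5 to the aromatic cyclopenta[c]pyran; the isolated trisubstituted alkenes react far more slowly.

## Compound list

1 | geranial, (2E)-3,7-dimethylocta-2,6-dienal | CC(C)=CCC/C(C)=C/C=O | starting material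
2 | allylboronic acid pinacol ester | C=CCB1OC(C)(C)C(C)(C)O1 | starting material
3 | pinacol borate ester of 4 | C=CC[C@H](OB1OC(C)(C)C(C)(C)O1)/C=C(\C)CCC=C(C)C | intermediate
4 | (4S,5E)-6,10-dimethylundeca-1,5,9-trien-4-ol | C=CC[C@H](O)/C=C(\C)CCC=C(C)C | intermediate
5 | bis(9-BBN) adduct: C1-borane, O4-borinate of 4 | C(CC[C@H](OB1C2CCCC1CCC2)/C=C(\C)CCC=C(C)C)B1C2CCCC1CCC2 | intermediate
6 | (4S,5E)-6,10-dimethylundeca-5,9-diene-1,4-diol | OCCC[C@H](O)/C=C(\C)CCC=C(C)C | intermediate
7 | (5S)-5-[(1E)-2,6-dimethylhepta-1,5-dien-1-yl]oxolan-2-ol (anomers) | OC1CC[C@@H](/C=C(\C)CCC=C(C)C)O1 | intermediate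
8 | (5S)-5-[(1E)-2,6-dimethylhepta-1,5-dien-1-yl]oxolan-2-one | O=C1CC[C@@H](/C=C(\C)CCC=C(C)C)O1 | intermediate
9 | diethyl (5S)-5-[(1E)-2,6-dimethylhepta-1,5-dien-1-yl]-4,5-dihydrofuran-2-yl phosphate | CCOP(=O)(OCC)OC1=CC[C@@H](/C=C(\C)CCC=C(C)C)O1 | intermediate
10 | diethyl [(5S)-5-((1E)-2,6-dimethylhepta-1,5-dien-1-yl)-2-oxooxolan-3-yl]phosphonate (C3 epimers) | CCOP(=O)(OCC)C1C[C@@H](/C=C(\C)CCC=C(C)C)OC1=O | intermediate
11 | methyl dimethoxyacetate | COC(=O)C(OC)OC | starting material
12 | but-3-enylmagnesium bromide | C=CCC[Mg]Br | starting material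
13 | bromomagnesium alkoxide of the methyl hemiketal of 14 | C=CCCC(OC)(O[Mg]Br)C(OC)OC | intermediate
14 | 1,1-dimethoxyhex-5-en-2-one | C=CCCC(=O)C(OC)OC | intermediate
15 | triethyl phosphonoacetate | CCOC(=O)CP(=O)(OCC)OCC | starting material
16 | ethyl (2E)-3-(dimethoxymethyl)hepta-2,6-dienoate | CCOC(=O)/C=C(/C(OC)OC)CCC=C | intermediate
17 | ozonide (3-substituted 1,2,4-trioxolane) of 16 | CCOC(=O)/C=C(/C(OC)OC)CCC1OCOO1 | intermediate
18 | ethyl (2E)-3-(dimethoxymethyl)-6-oxohex-2-enoate | CCOC(=O)/C=C(/C(OC)OC)CCC=O | intermediate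
19 | ethyl (2E,6E)-3-(dimethoxymethyl)-6-[(5S)-5-((1E)-2,6-dimethylhepta-1,5-dien-1-yl)-2-oxooxolan-3-ylidene]hex-2-enoate | CCOC(=O)/C=C(/C(OC)OC)CC/C=C1\C[C@@H](/C=C(\C)CCC=C(C)C)OC1=O | intermediate
20 | (2E,6E,9S,10E)-3-(dimethoxymethyl)-7-(hydroxymethyl)-11,15-dimethylhexadeca-2,6,10,14-tetraene-1,9-diol | OC/C=C(/C(OC)OC)CC/C=C(/CO)C[C@H](O)/C=C(\C)CCC=C(C)C | intermediate
21 | 1-O,7-(CH2O)-bis(tert-butyldimethylsilyl) ether of 20, 9-OH free | CC(C)(C)[Si](C)(C)OC/C=C(/C(OC)OC)CC/C=C(/CO[Si](C)(C)C(C)(C)C)C[C@H](O)/C=C(\C)CCC=C(C)C | intermediate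
22 | 9-O-acetate of 21 | CC(C)(C)[Si](C)(C)OC/C=C(/C(OC)OC)CC/C=C(/CO[Si](C)(C)C(C)(C)C)C[C@H](OC(C)=O)/C=C(\C)CCC=C(C)C | intermediate
23 | (2E,6E,9S,10E)-1-hydroxy-7-(hydroxymethyl)-3-(dimethoxymethyl)-11,15-dimethylhexadeca-2,6,10,14-tetraen-9-yl acetate | OC/C=C(/C(OC)OC)CC/C=C(/CO)C[C@H](OC(C)=O)/C=C(\C)CCC=C(C)C | intermediate
24 | (2E,6E,9S,10E)-3-(dimethoxymethyl)-7-formyl-11,15-dimethyl-1-oxohexadeca-2,6,10,14-tetraen-9-yl acetate (key-step precursor) | O=C/C=C(/C(OC)OC)CC/C=C(/C=O)C[C@H](OC(C)=O)/C=C(\C)CCC=C(C)C | intermediate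
25 | N-pyrrolidinyl dienamine of the C1 enal of 24 (C1=C7a and C7=C6) | C1CCN(C1)/C=C/C(C(OC)OC)=C\C/C=C(/C=O)C[C@H](OC(C)=O)/C=C(\C)CCC=C(C)C | intermediate
26 | cyclopentene dialdehyde: 2-formyl-3-(dimethoxymethyl)cyclopent-3-en-1-yl on the α-carbon of the C3 aldehyde (new centres unassigned) | CC(=O)O[C@H](/C=C(\C)CCC=C(C)C)CC(C=O)C1CC=C(C(OC)OC)C1C=O | intermediate
27 | (2S,3E)-1-[7-(dimethoxymethyl)-1-hydroxy-1,4a,5,7a-tetrahydrocyclopenta[c]pyran-4-yl]-4,8-dimethylnona-3,7-dien-2-yl acetate (C1, C4a, C7a unassigned) | CC(=O)O[C@H](/C=C(\C)CCC=C(C)C)CC1=COC(O)C2C1CC=C2C(OC)OC | intermediate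
28 | (2S,3E)-1-(7-formyl-1-hydroxy-1,4a,5,7a-tetrahydrocyclopenta[c]pyran-4-yl)-4,8-dimethylnona-3,7-dien-2-yl acetate | CC(=O)O[C@H](/C=C(\C)CCC=C(C)C)CC1=COC(O)C2C1CC=C2C=O | intermediate
29 | (2S,3E)-1-(7-formyl-4a,5-dihydrocyclopenta[c]pyran-4-yl)-4,8-dimethylnona-3,7-dien-2-yl acetate | CC(=O)O[C@H](/C=C(\C)CCC=C(C)C)CC1=COC=C2C1CC=C2C=O | intermediate
30 | (2S,3E)-1-(7-formylcyclopenta[c]pyran-4-yl)-4,8-dimethylnona-3,7-dien-2-yl acetate | CC(=O)O[C@H](/C=C(\C)CCC=C(C)C)Cc1cocc2c(C=O)ccc1-2 | target

## Step count and risks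

Total: 16 steps. Longest linear sequence: 13 steps (steps 1–4 and 8–16, from geranial); steps 5–7 make the second fragment.

Most likely to fail:

Step 14. The first-formed β,γ-unsaturated C1 iminium may tautomerise into the conjugated cyclopentenecarbaldehyde before the C3 enol oxygen closes the pyran ring, or the bis-enal may oligomerise. The fallback sets out from 24 and uses a stoichiometric, weakly basic amine. N-Methylaniline (1.2 equiv), N-methylanilinium trifluoroacetate (10 mol %) and 4 Å molecular sieves in benzene should give the N-aryl dienamine, which undergoes the intramolecular inverse-demand enamine–enal hetero-Diels–Alder reaction to the isolable 1-(N-methylanilino)-1,4a,5,7a-tetrahydrocyclopenta[c]pyran N,O-acetal F1. This aminal does not re-ionise readily, so the C1–O2 bond is held. Under the conditions of step 15, F1 loses N-methylaniline in place of water and its acetal is cleaved, which brings the material back to the route at 29.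

Step 15. Protic acid may ionise or transpose the allylic acetate, or hydrate and oligomerise the enol ethers before dehydration is complete. The fallback sets out from 27 and dehydrates under basic conditions. MsCl and Et3N in CH2Cl2 (−20 °C → rt) give the anomeric mesylate F2, which eliminates in the flask to the acetal-bearing dienyl ether F3. DDQ then gives the aromatic acetal F4. Its acetal now sits on the electron-rich five-membered ring and should hydrolyse on wet silica gel or with dilute aqueous oxalic acid, rejoining the route at 30.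

Step 4. The phosphate-to-phosphonate migration may be incomplete, or the enol phosphate may be lost by competing deprotonation. The fallback sets out from 8 and replaces steps 4 and 8 by an aldol condensation. The lithium enolate of 8 (LiN(i-Pr)2, THF, −78 °C) is added to aldehyde 18 to give the β-hydroxy lactone F5. MsCl and Et3N give the mesylate F6, and DBU eliminates it to the alkylidene lactone, rejoining the route at 19 (alkene geometry immaterial).

## Further compounds

F1 | step 14 | (2S,3E)-1-[7-(dimethoxymethyl)-1-(N-methylanilino)-1,4a,5,7a-tetrahydrocyclopenta[c]pyran-4-yl]-4,8-dimethylnona-3,7-dien-2-yl acetate | CC(=O)O[C@H](/C=C(\C)CCC=C(C)C)CC1=COC(N(C)c2ccccc2)C2C1CC=C2C(OC)OC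
F2 | step 15 | anomeric (C1) methanesulfonate of lactol 27 | CC(=O)O[C@H](/C=C(\C)CCC=C(C)C)CC1=COC(OS(C)(=O)=O)C2C1CC=C2C(OC)OC
F3 | step 15 | (2S,3E)-1-[7-(dimethoxymethyl)-4a,5-dihydrocyclopenta[c]pyran-4-yl]-4,8-dimethylnona-3,7-dien-2-yl acetate | CC(=O)O[C@H](/C=C(\C)CCC=C(C)C)CC1=COC=C2C1CC=C2C(OC)OC
F4 | step 15 | (2S,3E)-1-[7-(dimethoxymethyl)cyclopenta[c]pyran-4-yl]-4,8-dimethylnona-3,7-dien-2-yl acetate | CC(=O)O[C@H](/C=C(\C)CCC=C(C)C)Cc1cocc2c(C(OC)OC)ccc1-2
F5 | step 4 | ethyl (2E)-3-(dimethoxymethyl)-6-hydroxy-6-[(5S)-5-((1E)-2,6-dimethylhepta-1,5-dien-1-yl)-2-oxooxolan-3-yl]hex-2-enoate (diastereomers) | CCOC(=O)/C=C(/C(OC)OC)CCC(O)C1C[C@@H](/C=C(\C)CCC=C(C)C)OC1=O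
F6 | step 4 | 6-O-methanesulfonate of F5 | CCOC(=O)/C=C(/C(OC)OC)CCC(OS(C)(=O)=O)C1C[C@@H](/C=C(\C)CCC=C(C)C)OC1=O
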